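**Retrosynthetic overview**

1. The strategy rests on ring A: its oxygens at C6 and C8a are para and enclose C7–O and the C8 side chain. C6, C7, C8 and C8a are therefore the four ring carbons of a 3-isopropoxy-4-alkylcyclobutenedione, and C5 and C4a come from an (E)-alkenyl unit.
2. A Moore rearrangement of a 4-alkenyl-4-methoxycyclobutenone forms the C8a–C4a bond and closes ring A as the C8a phenol. The cyclobutenone comes from diisopropyl squarate (through its mono-allyl dione) and an (E)-alkenyllithium made from (3,4-dimethoxyphenyl)acetaldehyde and ethynylmagnesium bromide, with O-methylation of the carbinol.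
3. After ring A, desilylation and oxidation give the 2-hydroxydeoxybenzoin, and one carbon from DMF-DMA closes the pyranone (ring C).
4. End game: BCl3 frees the C7 hydroxyl, then cross-metathesis with 2-methyl-2-butene turns the C8 allyl group into prenyl.
5. Ring order: ring B is bought as the veratryl group, ring A is formed in step 6, ring C in step 9.

Key step: step 6

Assumption: the C8 side chain is carried as allyl and made into prenyl only in the last step, because prenyl-metal reagents attack carbonyls through their γ-carbon (reverse prenyl) and a prenyl alkene beside the freed C7 hydroxyl would be at risk under BCl3; the target has no stereocentre, so chiral intermediates are racemates or diastereomer mixtures.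

**Route**

Step 1
Reactants: 1 diisopropyl squarate; 2 allylmagnesium bromide
Product: 4 3-isopropoxy-4-(prop-2-enyl)cyclobut-3-ene-1,2-dione, via allyl carbinol 3 (not isolated)
Conditions: 2 (1.05 equiv), THF, −78 °C; aq NH4Cl; then 12 M HCl (cat.), CH2Cl2, 23 °C
Reagents that add atoms: none
Why: Grignard 1,2-addition to one squarate carbonyl gives carbinol 3, and acid-catalysed ionisation with loss of propan-2-ol (the standard conversion of squarate adducts into 3-alkoxy-4-alkylcyclobutenediones) should give 4, the allyl reagent having no α/γ ambiguity.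

Step 2
Reactants: 5 (3,4-dimethoxyphenyl)acetaldehyde; 6 ethynylmagnesium bromide
Product: 7 racemic 1-(3,4-dimethoxyphenyl)but-3-yn-2-ol
Conditions: 6 (1.5 equiv), THF, −78 → 0 °C; aq NH4Cl
Reagents that add atoms: none
Why: Grignard addition of the weakly basic acetylide to the aldehyde should outrun enolisation of the arylacetaldehyde; the new carbinol centre forms racemic and is later oxidised to the C4 carbonyl.

Step 3
Reactants: 7 racemic 1-(3,4-dimethoxyphenyl)but-3-yn-2-ol
Product: 8 racemic tert-butyl{[1-(3,4-dimethoxyphenyl)but-3-yn-2-yl]oxy}dimethylsilane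
Conditions: TBSCl, imidazole, DMF, 23 °C
Reagents that add atoms: tert-butyldimethylsilyl chloride CC(C)(C)[Si](C)(C)Cl
Why: Standard silyl ether formation masks the propargylic alcohol against the organometallic steps that follow.

Step 4
Reactants: 8 racemic tert-butyl{[1-(3,4-dimethoxyphenyl)but-3-yn-2-yl]oxy}dimethylsilane
Product: 10 racemic tert-butyl{[(E)-1-(3,4-dimethoxyphenyl)-4-iodobut-3-en-2-yl]oxy}dimethylsilane, via alkenylzirconocene chloride 9 (not isolated)
Conditions: Cp2Zr(H)Cl (1.3 equiv), THF, 23 °C, dark; then iodine, 0 °C; aq Na2S2O3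
Reagents that add atoms: iodine [I][I]
Why: Hydrozirconation adds Zr–H syn across the terminal alkyne with zirconium on the terminal carbon, and iodinolysis of the C–Zr bond of 9 proceeds with retention, so the (E)-alkenyl iodide is expected.

Step 5
Reactants: 10 racemic (E)-alkenyl iodide; 4 3-isopropoxy-4-(prop-2-enyl)cyclobut-3-ene-1,2-dione
Product: 13 4-[(E)-3-(tert-butyldimethylsilyloxy)-4-(3,4-dimethoxyphenyl)but-1-enyl]-3-isopropoxy-4-methoxy-2-(prop-2-enyl)cyclobut-2-en-1-one (racemic diastereomer mixture), via alkenyllithium 11 (not isolated), via lithium alkoxide 12 (not isolated)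
Conditions: 10, t-BuLi (2.0 equiv), Et2O, −78 °C; cannulate into 4, THF, −78 °C; MeOTf (3 equiv), −78 → 0 °C; aq NaHCO3
Reagents that add atoms: methyl trifluoromethanesulfonate COS(=O)(=O)C(F)(F)F
Why: Lithium–iodine exchange with retention of alkene geometry gives 11, which should add 1,2 to the more electrophilic carbonyl of 4 (the one next to the isopropoxy-bearing carbon, not the vinylogous ester carbonyl), and alkoxide 12 is O-methylated in the same flask by Williamson-type alkylation; the new quaternary centre forms without control and both diastereomers serve.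

Step 6
Reactants: 13 4-alkenyl-4-methoxycyclobutenone (racemic diastereomer mixture)
Product: 16 racemic 2-[1-(tert-butyldimethylsilyloxy)-2-(3,4-dimethoxyphenyl)ethyl]-5-isopropoxy-4-methoxy-6-(prop-2-enyl)phenol, via dienylketene 14 (not isolated), via cyclohexadienone 15 (not isolated)
Conditions: degassed toluene (0.02 M), 110 °C, Ar
Reagents that add atoms: none
Why: Heating should open the cyclobutenone by conrotatory 4π electrocyclic cleavage of the bond between the carbonyl carbon and the quaternary carbon, the methoxy donor turning outward and the alkenyl group inward, to give the (3Z)-dienylketene 14. A thermal 6π electrocyclisation of 14 then joins the ketene carbon to the distal alkene carbon (the C8a–C4a bond) and closes the six-membered carbocycle as dienone 15, which enolises to phenol 16; ring A is thus closed by disrotatory 6π electrocyclic ring closure. The closest known reaction type is the Moore rearrangement of 4-alkenyl-4-alkoxycyclobutenones to hydroquinone monoethers. No stereocentre is created: the quaternary centre of 13 and the sp3 ring carbon of 15 both become aromatic carbons, and the silyloxy carbinol is carried as the racemate. The step needs torquoselectivity and the right regiochemistry; the first is secured by the strong preference of the C4 oxygen donor for outward rotation, which places the alkene beside the ketene, and the second was fixed in step 5, so the former squarate carbons appear as C6 (OMe), C7 (O-isopropyl), C8 (allyl) and C8a (OH). Dilute, oxygen-free conditions should keep the ketene from intermolecular trapping and the electron-rich phenol from oxidation.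

Step 7
Reactants: 16 racemic silyl ether phenol
Product: 17 racemic 2-[2-(3,4-dimethoxyphenyl)-1-hydroxyethyl]-5-isopropoxy-4-methoxy-6-(prop-2-enyl)phenol
Conditions: TBAF, AcOH (1:1), THF, 0 → 23 °C, Ar
Reagents that add atoms: none
Why: Fluoride-mediated cleavage of the Si–O bond, buffered with acetic acid so that the oxidation-prone phenoxide is not generated, should free the benzylic alcohol.

Step 8
Reactants: 17 racemic phenol carbinol
Product: 18 2-(3,4-dimethoxyphenyl)-1-[2-hydroxy-4-isopropoxy-5-methoxy-3-(prop-2-enyl)phenyl]ethanone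
Conditions: activated MnO2 (15 equiv), CH2Cl2, 23 °C, Ar
Reagents that add atoms: none
Why: Heterogeneous MnO2 oxidation is selective for benzylic carbinols and should dehydrogenate the secondary alcohol to the aryl ketone, which is then stabilised by the hydrogen bond from the ortho phenol.

Step 9
Reactants: 18 2-hydroxydeoxybenzoin
Product: 20 3-(3,4-dimethoxyphenyl)-7-isopropoxy-6-methoxy-8-(prop-2-enyl)-4H-chromen-4-one, via enaminone 19 (not isolated)
Conditions: DMF-DMA (3 equiv), toluene, 95 °C; then AcOH (cat.), 23 °C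
Reagents that add atoms: N,N-dimethylformamide dimethyl acetal COC(OC)N(C)C
Why: Condensation of DMF-DMA at the doubly activated methylene gives enaminone 19, and intramolecular conjugate addition of the ortho phenol with loss of dimethylamine closes ring C (the standard deoxybenzoin route to isoflavones).

Step 10
Reactants: 20 7-isopropoxy-8-allyl isoflavone
Product: 21 3-(3,4-dimethoxyphenyl)-7-hydroxy-6-methoxy-8-(prop-2-enyl)-4H-chromen-4-one
Conditions: BCl3 (3 equiv), CH2Cl2, −78 → 0 °C; H2O quench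
Reagents that add atoms: none
Why: Lewis-acid ether cleavage by BCl3 is selective for the secondary isopropyl group, which leaves as 2-chloropropane, over the methyl ethers (none has a peri carbonyl to direct the reagent), and the monosubstituted allyl alkene should be inert.

Step 11
Reactants: 21 8-allyl-7-hydroxy isoflavone
Product: 22 3-(3,4-dimethoxyphenyl)-7-hydroxy-6-methoxy-8-(3-methylbut-2-enyl)-4H-chromen-4-one (target)
Conditions: second-generation Grubbs catalyst RuCl2(=CHPh)(H2IMes)(PCy3) (5 mol%), 2-methyl-2-butene (excess), CH2Cl2, 40 °C, sealed tube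
Reagents that add atoms: 2-methyl-2-butene CC=C(C)C
Why: Olefin cross-metathesis of the terminal allyl alkene with excess 2-methyl-2-butene exchanges the methylene terminus for an isopropylidene group, a well-used conversion of ortho-allylphenols into prenylphenols that tolerates the free phenol and the chromone.

**Compound list**

1 | diisopropyl squarate (3,4-diisopropoxycyclobut-3-ene-1,2-dione) | CC(C)OC1=C(OC(C)C)C(=O)C1=O | starting material
2 | allylmagnesium bromide | C=CC[Mg]Br | starting material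
3 | racemic 4-hydroxy-2,3-diisopropoxy-4-(prop-2-enyl)cyclobut-2-en-1-one (not isolated) | CC(C)OC1=C(OC(C)C)C(O)(CC=C)C1=O | intermediate
4 | 3-isopropoxy-4-(prop-2-enyl)cyclobut-3-ene-1,2-dione | CC(C)OC1=C(CC=C)C(=O)C1=O | intermediate
5 | (3,4-dimethoxyphenyl)acetaldehyde | COc1ccc(CC=O)cc1OC | starting material
6 | ethynylmagnesium bromide | C#C[Mg]Br | starting material
7 | racemic 1-(3,4-dimethoxyphenyl)but-3-yn-2-ol | COc1ccc(CC(O)C#C)cc1OC | intermediate
8 | racemic tert-butyl{[1-(3,4-dimethoxyphenyl)but-3-yn-2-yl]oxy}dimethylsilane | COc1ccc(CC(C#C)O[Si](C)(C)C(C)(C)C)cc1OC | intermediate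
9 | racemic chlorobis(cyclopentadienyl)[(E)-3-(tert-butyldimethylsilyloxy)-4-(3,4-dimethoxyphenyl)but-1-enyl]zirconium (not isolated) | COc1ccc(CC(/C=C/[Zr+2]Cl)O[Si](C)(C)C(C)(C)C)cc1OC.c1cc[cH-]c1.c1cc[cH-]c1 | intermediate
10 | racemic tert-butyl{[(E)-1-(3,4-dimethoxyphenyl)-4-iodobut-3-en-2-yl]oxy}dimethylsilane | COc1ccc(CC(/C=C/I)O[Si](C)(C)C(C)(C)C)cc1OC | intermediate
11 | racemic [(E)-3-(tert-butyldimethylsilyloxy)-4-(3,4-dimethoxyphenyl)but-1-enyl]lithium (not isolated) | COc1ccc(CC(/C=C/[Li])O[Si](C)(C)C(C)(C)C)cc1OC | intermediate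
12 | lithium 1-[(E)-3-(tert-butyldimethylsilyloxy)-4-(3,4-dimethoxyphenyl)but-1-enyl]-2-isopropoxy-4-oxo-3-(prop-2-enyl)cyclobut-2-en-1-olate, diastereomer mixture (not isolated) | [Li+].[O-]C1(/C=C/C(Cc2ccc(OC)c(OC)c2)O[Si](C)(C)C(C)(C)C)C(=O)C(CC=C)=C1OC(C)C | intermediate
13 | 4-[(E)-3-(tert-butyldimethylsilyloxy)-4-(3,4-dimethoxyphenyl)but-1-enyl]-3-isopropoxy-4-methoxy-2-(prop-2-enyl)cyclobut-2-en-1-one, racemic diastereomer mixture | COC1(/C=C/C(Cc2ccc(OC)c(OC)c2)O[Si](C)(C)C(C)(C)C)C(=O)C(CC=C)=C1OC(C)C | intermediate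
14 | racemic (3Z,5E)-7-(tert-butyldimethylsilyloxy)-8-(3,4-dimethoxyphenyl)-3-isopropoxy-4-methoxy-2-(prop-2-enyl)octa-1,3,5-trien-1-one (not isolated) | O=C=C(CC=C)\C(OC(C)C)=C(OC)/C=C/C(Cc1ccc(OC)c(OC)c1)O[Si](C)(C)C(C)(C)C | intermediate
15 | 6-[1-(tert-butyldimethylsilyloxy)-2-(3,4-dimethoxyphenyl)ethyl]-3-isopropoxy-4-methoxy-2-(prop-2-enyl)cyclohexa-2,4-dien-1-one, diastereomer mixture (not isolated) | O=C1C(CC=C)=C(OC(C)C)C(OC)=CC1C(Cc2ccc(OC)c(OC)c2)O[Si](C)(C)C(C)(C)C | intermediate
16 | racemic 2-[1-(tert-butyldimethylsilyloxy)-2-(3,4-dimethoxyphenyl)ethyl]-5-isopropoxy-4-methoxy-6-(prop-2-enyl)phenol | COc1cc(C(Cc2ccc(OC)c(OC)c2)O[Si](C)(C)C(C)(C)C)c(O)c(CC=C)c1OC(C)C | intermediate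
17 | racemic 2-[2-(3,4-dimethoxyphenyl)-1-hydroxyethyl]-5-isopropoxy-4-methoxy-6-(prop-2-enyl)phenol | COc1cc(C(O)Cc2ccc(OC)c(OC)c2)c(O)c(CC=C)c1OC(C)C | intermediate
18 | 2-(3,4-dimethoxyphenyl)-1-[2-hydroxy-4-isopropoxy-5-methoxy-3-(prop-2-enyl)phenyl]ethanone | COc1cc(C(=O)Cc2ccc(OC)c(OC)c2)c(O)c(CC=C)c1OC(C)C | intermediate
19 | 3-(dimethylamino)-2-(3,4-dimethoxyphenyl)-1-[2-hydroxy-4-isopropoxy-5-methoxy-3-(prop-2-enyl)phenyl]prop-2-en-1-one (not isolated) | COc1cc(C(=O)C(=CN(C)C)c2ccc(OC)c(OC)c2)c(O)c(CC=C)c1OC(C)C | intermediate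
20 | 3-(3,4-dimethoxyphenyl)-7-isopropoxy-6-methoxy-8-(prop-2-enyl)-4H-chromen-4-one | COc1ccc(-c2coc3c(CC=C)c(OC(C)C)c(OC)cc3c2=O)cc1OC | intermediate
21 | 3-(3,4-dimethoxyphenyl)-7-hydroxy-6-methoxy-8-(prop-2-enyl)-4H-chromen-4-one | COc1ccc(-c2coc3c(CC=C)c(O)c(OC)cc3c2=O)cc1OC | intermediate
22 | 3-(3,4-dimethoxyphenyl)-7-hydroxy-6-methoxy-8-(3-methylbut-2-enyl)-4H-chromen-4-one | COc1ccc(-c2coc3c(CC=C(C)C)c(O)c(OC)cc3c2=O)cc1OC | target

**Step count**

Total steps: 11. Longest linear sequence: 10 steps (steps 2 to 11, from aldehyde 5); step 1 is a one-step branch that joins at step 5.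

**Steps most likely to fail, with fallbacks**

Step 6 (Moore rearrangement). What may go wrong: thermal loss of silanol from the ortho-hydroxybenzylic silyl ether as it forms (quinone methide formation and oligomerisation), or oxidation of the very electron-rich phenol by traces of air. The fallback moves the carbinol oxidation in front of the rearrangement, so that the arene is formed directly as a hydrogen-bonded ortho-hydroxyaryl ketone.
- It sets out from 13. Buffered desilylation (TBAF, AcOH, THF, 0 °C) should give the allylic alcohol 4-[(E)-4-(3,4-dimethoxyphenyl)-3-hydroxybut-1-enyl]-3-isopropoxy-4-methoxy-2-(prop-2-enyl)cyclobut-2-en-1-one F1.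
- Dess–Martin periodinane (NaHCO3, CH2Cl2, 0 °C) should give the enone 4-[(E)-4-(3,4-dimethoxyphenyl)-3-oxobut-1-enyl]-3-isopropoxy-4-methoxy-2-(prop-2-enyl)cyclobut-2-en-1-one F2.
- Thermolysis in degassed toluene at 110 °C should pass through the acyl dienylketene (3Z,5E)-8-(3,4-dimethoxyphenyl)-3-isopropoxy-4-methoxy-2-(prop-2-enyl)octa-1,3,5-triene-1,7-dione F3 and the dienone 6-[(3,4-dimethoxyphenyl)acetyl]-3-isopropoxy-4-methoxy-2-(prop-2-enyl)cyclohexa-2,4-dien-1-one F4, whose enolisation gives the deoxybenzoin.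
- It comes back to the route at 18; steps 7 and 8 are then not needed.

Step 8 (MnO2 oxidation). What may go wrong: one-electron oxidation of the para-alkoxyphenol ring (phenoxyl radical coupling or quinone formation) competing with dehydrogenation of the carbinol, or surface-promoted dehydration of the benzylic alcohol to a stilbene. The fallback masks the phenol before the oxidation.
- It sets out from 16. NaH and MOMCl (THF/DMF, 0 °C) should give the MOM ether tert-butyl{1-[4-isopropoxy-5-methoxy-2-(methoxymethoxy)-3-(prop-2-enyl)phenyl]-2-(3,4-dimethoxyphenyl)ethoxy}dimethylsilane F5.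
- TBAF (THF, 23 °C) should give the alcohol 1-[4-isopropoxy-5-methoxy-2-(methoxymethoxy)-3-(prop-2-enyl)phenyl]-2-(3,4-dimethoxyphenyl)ethanol F6.
- Dess–Martin periodinane (CH2Cl2, 23 °C), now with no free phenol present, should give the ketone 1-[4-isopropoxy-5-methoxy-2-(methoxymethoxy)-3-(prop-2-enyl)phenyl]-2-(3,4-dimethoxyphenyl)ethanone F7.
- Mild acid methanolysis (2 M HCl, MeOH, 40 °C) removes the MOM group, which is activated by the ortho carbonyl; the fallback comes back to the route at 18.

Step 5 (alkenyllithium addition and in situ methylation). What may go wrong: deprotonation of the doubly activated allylic CH2 of dione 4 by the basic alkenyllithium in place of carbonyl addition, incomplete lithium–iodine exchange, or incomplete trapping of the hindered tertiary alkoxide. The fallback uses the far less basic acetylide and sets the alkene afterwards.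
- It sets out from 8 and 4. n-BuLi (THF, −78 °C) should give the lithium acetylide [3-(tert-butyldimethylsilyloxy)-4-(3,4-dimethoxyphenyl)but-1-ynyl]lithium F8.
- Addition of F8 to 4 at −78 °C should give the alkoxide lithium 1-[3-(tert-butyldimethylsilyloxy)-4-(3,4-dimethoxyphenyl)but-1-ynyl]-2-isopropoxy-4-oxo-3-(prop-2-enyl)cyclobut-2-en-1-olate F9.
- MeOTf should convert F9 into the alkynyl methyl ether 4-[3-(tert-butyldimethylsilyloxy)-4-(3,4-dimethoxyphenyl)but-1-ynyl]-3-isopropoxy-4-methoxy-2-(prop-2-enyl)cyclobut-2-en-1-one F10.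
- Semi-hydrogenation (H2, 1 atm, Pd on CaCO3 poisoned with Pb(OAc)2, quinoline, EtOAc, 23 °C, stopped after one equivalent of H2 to spare the allyl group) should give the (Z)-alkene 4-[(Z)-3-(tert-butyldimethylsilyloxy)-4-(3,4-dimethoxyphenyl)but-1-enyl]-3-isopropoxy-4-methoxy-2-(prop-2-enyl)cyclobut-2-en-1-one F11.
- Thermolysis under the conditions of step 6 should open F11 to the dienylketene (3Z,5Z)-7-(tert-butyldimethylsilyloxy)-8-(3,4-dimethoxyphenyl)-3-isopropoxy-4-methoxy-2-(prop-2-enyl)octa-1,3,5-trien-1-one F12, which closes to dienone 15 because the alkene geometry is lost on ring closure.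
- It comes back to the route at 16.

**Further compounds**

F1 | step 6 | 4-[(E)-4-(3,4-dimethoxyphenyl)-3-hydroxybut-1-enyl]-3-isopropoxy-4-methoxy-2-(prop-2-enyl)cyclobut-2-en-1-one | COC1(/C=C/C(O)Cc2ccc(OC)c(OC)c2)C(=O)C(CC=C)=C1OC(C)C
F2 | step 6 | 4-[(E)-4-(3,4-dimethoxyphenyl)-3-oxobut-1-enyl]-3-isopropoxy-4-methoxy-2-(prop-2-enyl)cyclobut-2-en-1-one | COC1(/C=C/C(=O)Cc2ccc(OC)c(OC)c2)C(=O)C(CC=C)=C1OC(C)C
F3 | step 6 | (3Z,5E)-8-(3,4-dimethoxyphenyl)-3-isopropoxy-4-methoxy-2-(prop-2-enyl)octa-1,3,5-triene-1,7-dione | O=C=C(CC=C)\C(OC(C)C)=C(OC)/C=C/C(=O)Cc1ccc(OC)c(OC)c1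
F4 | step 6 | 6-[(3,4-dimethoxyphenyl)acetyl]-3-isopropoxy-4-methoxy-2-(prop-2-enyl)cyclohexa-2,4-dien-1-one | O=C1C(CC=C)=C(OC(C)C)C(OC)=CC1C(=O)Cc2ccc(OC)c(OC)c2
F5 | step 8 | tert-butyl{1-[4-isopropoxy-5-methoxy-2-(methoxymethoxy)-3-(prop-2-enyl)phenyl]-2-(3,4-dimethoxyphenyl)ethoxy}dimethylsilane | COCOc1c(CC=C)c(OC(C)C)c(OC)cc1C(Cc2ccc(OC)c(OC)c2)O[Si](C)(C)C(C)(C)C
F6 | step 8 | 1-[4-isopropoxy-5-methoxy-2-(methoxymethoxy)-3-(prop-2-enyl)phenyl]-2-(3,4-dimethoxyphenyl)ethanol | COCOc1c(CC=C)c(OC(C)C)c(OC)cc1C(O)Cc2ccc(OC)c(OC)c2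
F7 | step 8 | 1-[4-isopropoxy-5-methoxy-2-(methoxymethoxy)-3-(prop-2-enyl)phenyl]-2-(3,4-dimethoxyphenyl)ethanone | COCOc1c(CC=C)c(OC(C)C)c(OC)cc1C(=O)Cc2ccc(OC)c(OC)c2
F8 | step 5 | [3-(tert-butyldimethylsilyloxy)-4-(3,4-dimethoxyphenyl)but-1-ynyl]lithium | COc1ccc(CC(C#C[Li])O[Si](C)(C)C(C)(C)C)cc1OC
F9 | step 5 | lithium 1-[3-(tert-butyldimethylsilyloxy)-4-(3,4-dimethoxyphenyl)but-1-ynyl]-2-isopropoxy-4-oxo-3-(prop-2-enyl)cyclobut-2-en-1-olate | [Li+].[O-]C1(C#CC(Cc2ccc(OC)c(OC)c2)O[Si](C)(C)C(C)(C)C)C(=O)C(CC=C)=C1OC(C)C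
F10 | step 5 | 4-[3-(tert-butyldimethylsilyloxy)-4-(3,4-dimethoxyphenyl)but-1-ynyl]-3-isopropoxy-4-methoxy-2-(prop-2-enyl)cyclobut-2-en-1-one | COC1(C#CC(Cc2ccc(OC)c(OC)c2)O[Si](C)(C)C(C)(C)C)C(=O)C(CC=C)=C1OC(C)C
F11 | step 5 | 4-[(Z)-3-(tert-butyldimethylsilyloxy)-4-(3,4-dimethoxyphenyl)but-1-enyl]-3-isopropoxy-4-methoxy-2-(prop-2-enyl)cyclobut-2-en-1-one | COC1(/C=C\C(Cc2ccc(OC)c(OC)c2)O[Si](C)(C)C(C)(C)C)C(=O)C(CC=C)=C1OC(C)C
F12 | step 5 | (3Z,5Z)-7-(tert-butyldimethylsilyloxy)-8-(3,4-dimethoxyphenyl)-3-isopropoxy-4-methoxy-2-(prop-2-enyl)octa-1,3,5-trien-1-one | O=C=C(CC=C)\C(OC(C)C)=C(OC)/C=C\C(Cc1ccc(OC)c(OC)c1)O[Si](C)(C)C(C)(C)C
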